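The numbers in the tables are simulated for an exercise, noise included.

I had no rate constants for this flask, so I read two numbers off the earlier runs, one for each end of its course.

| flask | starting material | reagent | second substrate | third substrate | remark | time |
|---|---|---|---|---|---|---|
| east | 0.25 M | 1.2 equiv | 2 equiv (fed, over 50 s) | 0.50 equiv | run made earlier; the fed solution adds 0.25 times the starting volume |  |
| south-west | 0.25 M | 1.9 equiv | 2 equiv (fed, over 50 s) | 0.50 equiv | run made earlier; the fed solution adds 0.25 times the starting volume |  |
| south | 0.12 M | 2.5 equiv | 2 equiv (fed, over 50 s) | 0.50 equiv | run made earlier; the fed solution adds 0.25 times the starting volume |  |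
| flask | 0.25 M | 2.50 equiv | 2.00 equiv (fed, over 50 s) | 0.500 equiv | the fed solution adds 0.25 times the starting volume | 25 min |

| run | time / min | target / % | starting material / % |
|---|---|---|---|
| east | 4.00 | 16 | 81 |
| east | 8.00 | 25 | 76 |
| east | 12.0 | 25 | 70 |
| east | 15.0 | 27 | 67 |
| east | 20.0 | 27 | 65 |
| south-west | 4.00 | 23 | 78 |
| south-west | 8.00 | 33 | 63 |
| south-west | 12.0 | 39 | 56 |
| south-west | 15.0 | 39 | 55 |
| south-west | 20.0 | 43 | 53 |
| south | 2.00 | 10 | 90 |
| south | 5.00 | 22 | 76 |
| south | 10.0 | 33 | 65 |
| south | 15.0 | 42 | 54 |
| south | 20.0 | 43 | 49 |

(readings scatter by 1.5 percentage points)

- amounts are per litre of the starting volume; all of the dose is in the solution fed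

- amount of target in the flask at 25 min, in percent of the starting material charged
- amount of starting material in the flask at 25 min, in percent of the starting material charged
- amount of over-reaction product in the flask at 25 min, in percent of the starting material charged
- concentration of reagent at 25 min, in M

The first end is the flask with reagent held at its charge, where starting material decays first-order with a time constant τ. The south run lost 24.0% by 5.00 min. The flask has the same equivalents at 2.08 times the concentration, so, taking the rate as first order in reagent, I got τ = 8.75 min, and this end leaves 5.73% at 25 min.

The second end is the flask with its whole charge of reagent consumed. If the east and south-west runs had consumed theirs by 20.0 min, their readings cost 3.43 and 4.04. Their mean, 3.74, is my reading of the reagent price c, the equivalents of reagent consumed per equivalent of starting material lost. Treating reagent as the limiting reagent, I estimated a stopping level F = 33.1% of starting material for the flask.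

That estimate stands higher than the first end's figure, so I expected the flask to approach F. I joined the ends with an exponential from the full charge down to F that keeps the starting slope. Its time constant is τ times the fraction lost at F, 5.85 min, and at 25 min it gives 34.0% starting material.

The forecast gave 50% target, 43% starting material, 7% over-reaction product and 0.04 M reagent, judging that “reagent seems to be used up wastefully, at about 3.5–4 equiv per starting material converted”. Its starting material stands above my figure.

The flask gave 47.8% target, 35.6% starting material, 16.5% over-reaction product and 0.0386 M reagent.

    second substrate + reagent → second product (k = 0.00340 M⁻¹ s⁻¹)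
    third substrate + reagent → third product (k = 0.0110 M⁻¹ s⁻¹)
    starting material + reagent → target (k = 0.00450 M⁻¹ s⁻¹)
    reagent + target → over-reaction product (k = 0.00230 M⁻¹ s⁻¹)

Reckoned as for my reading of 3.74, the flask's price c was 3.58 at 25 min, and the same flask read at 15 min gave 3.55. By 5.00 min the flask's third-substrate step had 75% of its turnover up to 25 min behind it, and the step to target had 59%. In the flask, from 12.5 min to 25 min, as reagent fell from 21.8% of its charge to 7.7%, target went from 44.1% to 47.8% and over-reaction product from 11.2% to 16.5%.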